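**Retrosynthetic overview**

1. Target ⇒ 7-O-benzyl-5,8-dihydroxyflavone by O7-debenzylation and O8-methylation; the 5-OH is hydrogen-bonded to C4=O, so O8 is the only phenol that alkylates.
2. Feature used: C5 and C8 of ring A carry para oxygens, so ring A can be a 1,4-benzoquinone in which C8a is β to both the C5 quinone carbonyl and the C4 ketone. Disconnect O1–C8a ⇒ 2-benzyloxy-5-(3-aryl-3-oxopropanoyl)-1,4-benzoquinone (oxa-Michael addition of the diketone enol oxygen, then aromatisation).
3. Acylquinone ⇒ oxidative demethylation of the hydroquinone dimethyl ether 1,3-diketone ⇒ Claisen condensation of 4-benzyloxy-2,5-dimethoxyacetophenone with methyl 3,4,5-trimethoxybenzoate.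
4. Acetophenone ⇒ Friedel–Crafts acetylation of 2-benzyloxy-1,4-dimethoxybenzene ⇒ benzylation of 2,5-dimethoxyphenol ⇒ Dakin oxidation of 2,5-dimethoxybenzaldehyde.
5. Ring order: rings A and B are bought as benzenes; ring C is the only ring built, in step 6.

Key step: step 6

Remark on the chemistry: quinone 9 is assumed to survive a cold, rapid extractive work-up and is carried into step 6 without purification; should it close in the oxidation flask, the result of step 6 is simply reached earlier.

**Route**

Step 1
Reactants: 1 2,5-dimethoxybenzaldehyde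
Product: 3 2,5-dimethoxyphenol, via 2,5-dimethoxyphenyl formate 2 (not isolated)
Conditions: 30% aq. H2O2 (1.3 equiv), H2SO4 (cat.), MeOH, 20 °C
Reagents that add atoms: hydrogen peroxide, OO
Why: Dakin oxidation, in which acid-catalysed Baeyer–Villiger-type aryl migration in the peroxide adduct of the electron-rich aldehyde gives formate 2, which methanol cleaves to the phenol in the same flask.

Step 2
Reactants: 3 2,5-dimethoxyphenol; 4 benzyl bromide
Product: 5 2-benzyloxy-1,4-dimethoxybenzene
Conditions: K2CO3, acetone, reflux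
Reagents that add atoms: benzyl bromide (compound 4), BrCc1ccccc1
Why: Williamson ether synthesis of a phenoxide with a reactive benzylic bromide, for which O-alkylation is the only likely course.

Step 3
Reactants: 5 2-benzyloxy-1,4-dimethoxybenzene
Product: 6 1-(4-benzyloxy-2,5-dimethoxyphenyl)ethanone
Conditions: Ac2O (1.5 equiv), Sc(OTf)3 (10 mol %), MeNO2, 40 °C
Reagents that add atoms: acetic anhydride, CC(=O)OC(C)=O
Why: Friedel–Crafts acylation under mild metal-triflate catalysis should go to the one position that is para to OBn and ortho to OMe (the pattern of 1,2,4-trialkoxybenzenes), should spare the benzyl ether, and stops at mono-acylation because the ketone deactivates the ring.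

Step 4
Reactants: 6 1-(4-benzyloxy-2,5-dimethoxyphenyl)ethanone; 7 methyl 3,4,5-trimethoxybenzoate
Product: 8 1-(4-benzyloxy-2,5-dimethoxyphenyl)-3-(3,4,5-trimethoxyphenyl)propane-1,3-dione
Conditions: NaH (2.5 equiv), THF, reflux; then aq. HCl, 0 °C
Reagents that add atoms: methyl 3,4,5-trimethoxybenzoate (compound 7), COC(=O)c1cc(OC)c(OC)c(OC)c1
Why: Crossed Claisen condensation of the methyl ketone enolate with a non-enolisable aryl ester, driven by irreversible deprotonation of the 1,3-diketone formed.

Step 5
Reactants: 8 1-(4-benzyloxy-2,5-dimethoxyphenyl)-3-(3,4,5-trimethoxyphenyl)propane-1,3-dione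
Product: 9 2-benzyloxy-5-[3-oxo-3-(3,4,5-trimethoxyphenyl)propanoyl]-1,4-benzoquinone
Conditions: (NH4)2Ce(NO3)6 (2.2 equiv), MeCN–H2O 3:1, 0 °C, 10 min; cold extractive work-up, used crude at once
Reagents that add atoms: water, O
Why: Oxidative demethylation of a hydroquinone dimethyl ether by tetravalent cerium, in which the 1,2,4-trialkoxy ring A is the most easily oxidised arene, water adds at the two para methoxy-bearing carbons and methanol is lost, while the benzyl ether and the 3,4,5-trimethoxybenzoyl ring are harder to oxidise and the short time at 0 °C limits oxidation of the diketone enol.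

Step 6
Reactants: 9 2-benzyloxy-5-[3-oxo-3-(3,4,5-trimethoxyphenyl)propanoyl]-1,4-benzoquinone
Product: 11 7-benzyloxy-5,8-dihydroxy-2-(3,4,5-trimethoxyphenyl)chromen-4-one, via 8aH-chromene-4,8-dione adduct 10 (not isolated)
Conditions: NaOAc (0.2 equiv), AcOH–CH2Cl2 1:4, 0.01 M, argon, 20 °C
Reagents that add atoms: none
Why: Proposed new method: the oxygen of the Z-enol on the aryl-ketone side of the 1,3-diketone adds to the quinone CH next to the acyl-bearing carbon (the future C8a), which is β to both the C5 quinone carbonyl and the C4 ketone, with acetate relaying the enol proton to the quinone oxygen; adduct 10 then loses its C8a proton toward C8=O, and the aromatisation of ring A to the hydroquinone makes the closure irreversible. The closest known reaction types are the conjugate addition of amines, thiols, halide and carbon nucleophiles to C3 of 2-acyl-1,4-benzoquinones and the 6-endo oxa-Michael closure of 2'-hydroxychalcones to flavanones. Ring C closes in a 6-endo-trig mode by forming O1–C8a. The C8a stereocentre of 10 is transient and is erased on tautomerisation, so no stereocontrol is needed. The step needs O- over C-attack and C8a over the other electrophilic sites: attack through C3 would give a four-membered ring, C6 and C7 are out of reach of the tether, addition to the C5 carbonyl gives only a reversible hemiketal, and high dilution holds back intermolecular Michael addition and quinone–hydroquinone hydrogen exchange.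

Step 7
Reactants: 11 7-benzyloxy-5,8-dihydroxy-2-(3,4,5-trimethoxyphenyl)chromen-4-one
Product: 12 7-benzyloxy-5-hydroxy-8-methoxy-2-(3,4,5-trimethoxyphenyl)chromen-4-one
Conditions: MeI (1.1 equiv), K2CO3 (1.5 equiv), degassed acetone, argon, 40 °C
Reagents that add atoms: iodomethane, CI
Why: Williamson methylation with one equivalent of MeI should be selective for the 8-OH, because the 5-OH is locked in a hydrogen bond to the C4 carbonyl and is far less acidic and nucleophilic, and exclusion of oxygen protects the hydroquinone monoanion.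

Step 8
Reactants: 12 7-benzyloxy-5-hydroxy-8-methoxy-2-(3,4,5-trimethoxyphenyl)chromen-4-one
Product: 13 5,7-dihydroxy-8-methoxy-2-(3,4,5-trimethoxyphenyl)chromen-4-one (3',4',5'-trimethoxywogonin)
Conditions: H2 (1 atm), 10% Pd/C, EtOAc–MeOH, 20 °C
Reagents that add atoms: none
Why: Catalytic hydrogenolysis of a benzyl aryl ether at atmospheric pressure, under which the vinylogous-ester C2=C3 bond of the chromone and the four methyl ethers should be untouched.

**Compound list**

1 | 2,5-dimethoxybenzaldehyde | COc1ccc(OC)c(C=O)c1 | starting material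
2 | 2,5-dimethoxyphenyl formate | COc1ccc(OC)c(OC=O)c1 | intermediate (not isolated)
3 | 2,5-dimethoxyphenol | COc1ccc(OC)c(O)c1 | intermediate
4 | benzyl bromide | BrCc1ccccc1 | starting material
5 | 2-benzyloxy-1,4-dimethoxybenzene | COc1ccc(OC)c(OCc2ccccc2)c1 | intermediate
6 | 1-(4-benzyloxy-2,5-dimethoxyphenyl)ethanone | CC(=O)c1cc(OC)c(OCc2ccccc2)cc1OC | intermediate
7 | methyl 3,4,5-trimethoxybenzoate | COC(=O)c1cc(OC)c(OC)c(OC)c1 | starting material
8 | 1-(4-benzyloxy-2,5-dimethoxyphenyl)-3-(3,4,5-trimethoxyphenyl)propane-1,3-dione | COc1cc(C(=O)CC(=O)c2cc(OC)c(OCc3ccccc3)cc2OC)cc(OC)c1OC | intermediate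
9 | 2-benzyloxy-5-[3-oxo-3-(3,4,5-trimethoxyphenyl)propanoyl]-1,4-benzoquinone | O=C1C=C(OCc2ccccc2)C(=O)C=C1C(=O)CC(=O)c1cc(OC)c(OC)c(OC)c1 | intermediate
10 | 7-benzyloxy-5-hydroxy-2-(3,4,5-trimethoxyphenyl)-8aH-chromene-4,8-dione (racemic at C8a, transient) | COc1cc(C2=CC(=O)C3=C(O)C=C(OCc4ccccc4)C(=O)C3O2)cc(OC)c1OC | intermediate (not isolated)
11 | 7-benzyloxy-5,8-dihydroxy-2-(3,4,5-trimethoxyphenyl)chromen-4-one | COc1cc(-c2cc(=O)c3c(O)cc(OCc4ccccc4)c(O)c3o2)cc(OC)c1OC | intermediate
12 | 7-benzyloxy-5-hydroxy-8-methoxy-2-(3,4,5-trimethoxyphenyl)chromen-4-one | COc1cc(-c2cc(=O)c3c(O)cc(OCc4ccccc4)c(OC)c3o2)cc(OC)c1OC | intermediate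
13 | 5,7-dihydroxy-8-methoxy-2-(3,4,5-trimethoxyphenyl)chromen-4-one | COc1cc(-c2cc(=O)c3c(O)cc(O)c(OC)c3o2)cc(OC)c1OC | target

**Summary**

Total step count: 8. Longest linear sequence: 8 steps (1 to 13); 4 and 7 enter as commercial reagents.

**Steps most likely to fail**

1. Step 6. The enol oxygen may add too slowly. Then intermolecular C-Michael addition of one diketone to another quinone, or hydrogen transfer from product hydroquinone 11 to unreacted quinone 9, or displacement of the benzyloxy group at C7 by acetate could take over. The fallback uses known chemistry, sets out from 7 and returns at 11.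
   - Claisen condensation of 7 with methyl acetate (NaH, THF, reflux) should give methyl 3-oxo-3-(3,4,5-trimethoxyphenyl)propanoate F1.
   - Thermal condensation of F1 with phloroglucinol (neat, 240 °C) should give 5,7-dihydroxy-2-(3,4,5-trimethoxyphenyl)chromen-4-one F2.
   - Benzylation of the unchelated 7-OH with 4 (K2CO3, acetone) should give 7-benzyloxy-5-hydroxy-2-(3,4,5-trimethoxyphenyl)chromen-4-one F3.
   - Elbs persulfate oxidation (K2S2O8, aq. KOH–pyridine, 15 °C) should place a sulfate para to the 5-OH, giving potassium 7-benzyloxy-5-hydroxy-4-oxo-2-(3,4,5-trimethoxyphenyl)chromen-8-yl sulfate F4.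
   - Acid hydrolysis of F4 (aq. HCl, Na2SO3, 90 °C) should give 11, which rejoins the route before step 7.

2. Step 5. Tetravalent cerium may oxidise the enolised 1,3-diketone by one electron (radical coupling, nitrate trapping), or the quinone may close in the oxidising medium and the resulting hydroquinone be over-oxidised. The fallback changes ring A's oxidation level before the diketone exists and forms the quinone by a neutral dehydrogenation. It sets out from 6 and returns at 9.
   - Oxidation of 6 with (NH4)2Ce(NO3)6 (MeCN–H2O, 0 °C) should give 2-acetyl-5-benzyloxy-1,4-benzoquinone F5.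
   - Reduction with aq. Na2S2O4 should give 1-(4-benzyloxy-2,5-dihydroxyphenyl)ethanone F6.
   - C-Aroylation of the lithium polyanion of F6 (LiN(SiMe3)2, 4 equiv, THF, −78 °C to 20 °C) with commercial 3,4,5-trimethoxybenzoyl chloride should give 1-(4-benzyloxy-2,5-dihydroxyphenyl)-3-(3,4,5-trimethoxyphenyl)propane-1,3-dione F7. F7 is kept away from acid to avoid cyclodehydration through its 2'-OH.
   - Ag2O (MgSO4, CH2Cl2–Et2O, 20 °C) should oxidise F7 to 9.

3. Step 3. The Lewis acid may remove or C-migrate the benzyl group, or demethylate the methoxy group ortho to the new ketone. The fallback replaces electrophilic acylation by halogen–metal exchange. It sets out from 5 and returns at 6.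
   - Bromination with N-bromosuccinimide (MeCN, 0 °C) at the same para-to-OBn position should give 1-benzyloxy-4-bromo-2,5-dimethoxybenzene F8.
   - Bromine–lithium exchange (n-BuLi, THF, −78 °C) should give (4-benzyloxy-2,5-dimethoxyphenyl)lithium F9.
   - Trapping F9 with N-methoxy-N-methylacetamide should give 6.

**Further compounds**

F1 | step 6 | methyl 3-oxo-3-(3,4,5-trimethoxyphenyl)propanoate | COC(=O)CC(=O)c1cc(OC)c(OC)c(OC)c1
F2 | step 6 | 5,7-dihydroxy-2-(3,4,5-trimethoxyphenyl)chromen-4-one | COc1cc(-c2cc(=O)c3c(O)cc(O)cc3o2)cc(OC)c1OC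
F3 | step 6 | 7-benzyloxy-5-hydroxy-2-(3,4,5-trimethoxyphenyl)chromen-4-one | COc1cc(-c2cc(=O)c3c(O)cc(OCc4ccccc4)cc3o2)cc(OC)c1OC
F4 | step 6 | potassium 7-benzyloxy-5-hydroxy-4-oxo-2-(3,4,5-trimethoxyphenyl)chromen-8-yl sulfate | COc1cc(-c2cc(=O)c3c(O)cc(OCc4ccccc4)c(OS(=O)(=O)[O-])c3o2)cc(OC)c1OC.[K+]
F5 | step 5 | 2-acetyl-5-benzyloxy-1,4-benzoquinone | CC(=O)C1=CC(=O)C(OCc2ccccc2)=CC1=O
F6 | step 5 | 1-(4-benzyloxy-2,5-dihydroxyphenyl)ethanone | CC(=O)c1cc(O)c(OCc2ccccc2)cc1O
F7 | step 5 | 1-(4-benzyloxy-2,5-dihydroxyphenyl)-3-(3,4,5-trimethoxyphenyl)propane-1,3-dione | COc1cc(C(=O)CC(=O)c2cc(O)c(OCc3ccccc3)cc2O)cc(OC)c1OC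
F8 | step 3 | 1-benzyloxy-4-bromo-2,5-dimethoxybenzene | COc1cc(OCc2ccccc2)c(OC)cc1Br
F9 | step 3 | (4-benzyloxy-2,5-dimethoxyphenyl)lithium | COc1cc(OCc2ccccc2)c(OC)cc1[Li]
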